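From 12.0 h to 30.0 h triple product in the midnight run reads flat, at a mean of 61.0%. That reading is kept as the branch share: the part of the substrate ending as triple product once the ladder from substrate through first and double product has run through, a selectivity.

| setting | noon | midnight | east | south |
|---|---|---|---|---|
| substrate | 10 mM | 10 mM | 10 mM | 10 mM |
| partner | 7.1 mM | 59 mM | 5.00 mM | 40.0 mM |
| remark | run made earlier | run made earlier |  |  |
| time |  |  | 2.5 d | 2.5 d |

| run | time / h | triple product / % | double product / % | substrate / % |
|---|---|---|---|---|
| noon | 1.50 | 0 | 1.1 | 88.7 |
| noon | 5.00 | 2.1 | 5.4 | 70.0 |
| noon | 8.00 | 3.6 | 2.1 | 63.8 |
| noon | 12.0 | 4.4 | 5.3 | 59.9 |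
| noon | 20.0 | 6.8 | 5.6 | 55.5 |
| noon | 25.0 | 5.7 | 4.1 | 57.7 |
| noon | 30.0 | 7.8 | 7.4 | 56.9 |
| midnight | 1.50 | 24.7 | 8.3 | 30.6 |
| midnight | 5.00 | 54.2 | 0.1 | 4.6 |
| midnight | 8.00 | 57.1 | 0 | 2.1 |
| midnight | 12.0 | 60.0 | 0 | 0 |
| midnight | 20.0 | 63.4 | 0 | 0 |
| midnight | 25.0 | 60.3 | 0.7 | 0.1 |
| midnight | 30.0 | 60.4 | 0 | 0 |

(standard deviation of a reading: 1 percentage point)

- which of these holds the largest part of the substrate at the end of east (substrate / first product / triple product / double product)
- which of these holds the largest part of the substrate at the end of south (substrate / first product / triple product / double product)
- final triple product in south, as a percentage of the substrate charged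

At the last midnight reading substrate stands at 0% and double product at 0%. Even at 3 partners per substrate, 29.0 mM of partner remains in midnight, yet triple product there no longer rises. This reckoning therefore takes the missing 39.0% as a dead branch, not a waiting intermediate. If two competing steps are each first order in partner, their rate ratio holds as partner falls, so this reckoning carries the share over to south.

For triple product not to hold the largest part in south, substrate, first product or double product would have to stand above it at the end. South charges 4.00 equivalents against 3, so at least 10.0 mM of partner stays. With the rate taken as proportional to partner and midnight's partner taken as charged, the substrate half-life at that partner level, estimated from the first midnight reading, is 5.18 h, and 2.5 d spans 11.6 of them. So this reckoning, assuming that first product clears as it did in midnight, puts the end of south at the branch share. In east partner is the limiting reagent, and each substrate reacting takes at least one, so at least 50.0% of the substrate stays.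

The forecast names substrate for east and triple product for south, with 51% triple product (range 41% to 58%), “a close call against first product”, which is lower than this reckoning.

The flask gives 62.1% triple product in south and 66.6% substrate in east, on these steps:

    substrate + partner → first product + released group (k = 15.0 M⁻¹ h⁻¹)
    partner + first product → double product + released group (k = 28.0 M⁻¹ h⁻¹)
    partner + double product → triple product + released group (k = 64.0 M⁻¹ h⁻¹)
    partner + double product → over-reaction product (k = 39.0 M⁻¹ h⁻¹)

South's triple product stands 1.1 percentage points above the branch share, and the rest of south is over-reaction product, 37.9%. The neighbour flask, south with 24 mM of partner instead, has 2.40 equiv, and it ends with 11.5% substrate and 0.16% of its partner. Triple and over-reaction product there hold 73.8% together, of which the branch share gives 45.1% as triple product, and that flask holds 45.9%.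

(The data are simulated from invented constants; noise was put on by code.)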